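**Retrosynthetic overview**

- The target comes from its 3,5-di-O-benzyl ether by hydrogenolysis. Ring C is closed last, by cyclodehydration (O1–C2) of a 1,3-diketone that a Baker–Venkataraman shift (C2–C3 bond) makes from the C8a–O 3,4,5-trimethoxybenzoate of a ring-A α-benzyloxy ketone.
- That ketone is cut at C4a–C4 and C5–O: a ring-A aryne with its triple bond between C4a and C5 takes up benzyloxyacetic acid in one step (aryne 1,2-oxyacylation), the aryne being released from an ortho-silylaryl triflate.
- The silyl triflate comes from 2,3-dimethoxyphenol by two directed lithiations that each have only one possible site: OMOM-directed at C4a (giving C4a–OH, later the triflate), then carbamate-directed at C5 (giving C5–SiMe3). Triflate on C4a and silicon on C5 release the same aryne as the opposite placement, but a carbamate on the C5 oxygen would have to choose between two oxygen-flanked ortho hydrogens (C4a and C6).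
- Feature: on ring A the C5 hydroxyl and the C4 carbonyl sit on neighbouring carbons C5 and C4a, and C4a is flanked on its other side by the C8a oxygen. That oxygen polarises the C4a–C5 aryne so that oxygen enters at C5 and carbon at C4a, and it leaves C5–OH free while C8a–O stays a MOM ether, which fixes the 7,8- and not the 6,7-dimethoxy pattern.
- Ring order: rings A and B are bought; ring C is the only ring formed (step 11).

Key step: step 6

Remark: ring-A carbons are named by flavone numbering (C4a, C5, C6, C7, C8, C8a) from the first step on; diketone 20 is drawn in its open diketo form, and its enol or cyclic hemiketal forms would react alike in step 11.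

**Step 1**
Reactants: 1 2,3-dimethoxyphenol
Product: 2 1,2-dimethoxy-3-(methoxymethoxy)benzene
Conditions: NaH, MOMCl, DMF, 0 °C → rt
Reagents that add atoms: chloromethyl methyl ether, COCCl
Why: Williamson-type O-alkylation of the sodium phenoxide by the reactive α-chloro ether should give the MOM ether, which masks the C8a oxygen and directs the lithiation of step 2.

**Step 2**
Reactants: 2 1,2-dimethoxy-3-(methoxymethoxy)benzene
Product: 5 3,4-dimethoxy-2-(methoxymethoxy)phenol, via aryllithium 3 (not isolated), via dimethyl arylboronate 4 (not isolated)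
Conditions: n-BuLi, THF, 0 °C; B(OMe)3, −78 °C → rt; AcOH, 30% aq. H2O2, 0 °C → rt
Reagents that add atoms: hydrogen peroxide, OO (supplies the phenol oxygen); trimethyl borate, COB(OC)OC (its boron and methoxy groups are present in intermediate 4 only)
Why: Directed ortho-metalation, in which the OMOM group is the strongest director and has a single free ortho position (C4a), followed by borylation and peroxide oxidation of the C–B bond, should place the hydroxyl on C4a.

**Step 3**
Reactants: 5 3,4-dimethoxy-2-(methoxymethoxy)phenol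
Product: 6 3,4-dimethoxy-2-(methoxymethoxy)phenyl N-(propan-2-yl)carbamate
Conditions: i-PrNCO, Et3N (cat.), CH2Cl2, rt
Reagents that add atoms: isopropyl isocyanate, CC(C)N=C=O
Why: Amine-catalysed addition of the phenol to the isocyanate (carbamoylation) should give an O-aryl carbamate that is a strong metalation director and can later be removed under mild base.

**Step 4**
Reactants: 6 3,4-dimethoxy-2-(methoxymethoxy)phenyl N-(propan-2-yl)carbamate
Product: 10 3,4-dimethoxy-2-(methoxymethoxy)-6-(trimethylsilyl)phenyl N-(propan-2-yl)carbamate, via N-silyl carbamate 7 (not isolated), via aryllithium 8 (not isolated), via N-silyl C-silyl carbamate 9 (not isolated)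
Conditions: TBSOTf, TMEDA, Et2O, 0 °C → rt; n-BuLi, TMEDA, −78 °C; Me3SiCl, −78 °C → rt; aq. NaHSO4 work-up
Reagents that add atoms: chlorotrimethylsilane, C[Si](C)(C)Cl; tert-butyldimethylsilyl trifluoromethanesulfonate, CC(C)(C)[Si](C)(C)OS(=O)(=O)C(F)(F)F (its silyl group is present in intermediates 7 to 9 only)
Why: Carbamate-directed ortho-metalation after in-situ N-silylation should lithiate C5, the only hydrogen ortho to the carbamate oxygen, and Me3SiCl traps the aryllithium, the N-silyl group being lost on the mildly acidic work-up.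

**Step 5**
Reactants: 10 3,4-dimethoxy-2-(methoxymethoxy)-6-(trimethylsilyl)phenyl N-(propan-2-yl)carbamate
Product: 12 3,4-dimethoxy-2-(methoxymethoxy)-6-(trimethylsilyl)phenyl trifluoromethanesulfonate, via silylphenol 11 (not isolated)
Conditions: Et2NH, DBU, MeCN, 40 °C; then PhNTf2, rt → 40 °C
Reagents that add atoms: N-phenylbis(trifluoromethanesulfonimide), O=S(=O)(N(c1ccccc1)S(=O)(=O)C(F)(F)F)C(F)(F)F
Why: The N-monoalkyl carbamate should cleave by base-induced E1cB elimination to the isocyanate (trapped by Et2NH as a urea), and the phenoxide is then O-sulfonylated in the same flask (triflation).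

**Step 6**
Reactants: 12 3,4-dimethoxy-2-(methoxymethoxy)-6-(trimethylsilyl)phenyl trifluoromethanesulfonate; 13 benzyloxyacetic acid
Product: 15 2-(benzyloxy)-1-[6-hydroxy-3,4-dimethoxy-2-(methoxymethoxy)phenyl]ethanone, via aryne 14 (not isolated)
Conditions: CsF, THF, 125 °C (sealed tube)
Reagents that add atoms: none
Why: Fluoride removes the silyl group from C5 and the aryl anion expels the C4a triflate, giving aryne 14 (Kobayashi 1,2-elimination). The caesium carboxylate of 13 should bond through oxygen to C5, the end of the triple bond that is meta to the C8a OMOM group, because the inductively withdrawing C8a oxygen distorts the aryne and stabilises the negative charge that develops on the adjacent C4a. The C4a carbanion then adds to the carbonyl group of the freshly formed aryl ester, and the strained four-membered alkoxide collapses with C–O cleavage, leaving the acyl group on C4a (the future C4 carbonyl) and a phenoxide on C5; the closest known reaction type is this same formal insertion of silylaryl-triflate-derived arynes into the acyl C–O bond of carboxylic acids with CsF in hot THF, which gives ortho-hydroxyaryl ketones. No ring is closed and no stereocentre is formed. The step needs site selectivity in the O-addition, secured by the C8a alkoxy group flanking the triple bond, and acyl transfer ahead of protonation of the C4a anion, favoured by the adjacent ester carbonyl and the hot aprotic medium.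

**Step 7**
Reactants: 15 2-(benzyloxy)-1-[6-hydroxy-3,4-dimethoxy-2-(methoxymethoxy)phenyl]ethanone
Product: 16 2-(benzyloxy)-1-[6-(benzyloxy)-3,4-dimethoxy-2-(methoxymethoxy)phenyl]ethanone
Conditions: BnBr, K2CO3, DMF, 60 °C
Reagents that add atoms: benzyl bromide, BrCc1ccccc1
Why: Williamson O-benzylation of the hydrogen-bonded C5 phenoxide should cap C5–O so that only C8a–O can be acylated later.

**Step 8**
Reactants: 16 2-(benzyloxy)-1-[6-(benzyloxy)-3,4-dimethoxy-2-(methoxymethoxy)phenyl]ethanone
Product: 17 2-(benzyloxy)-1-[6-(benzyloxy)-2-hydroxy-3,4-dimethoxyphenyl]ethanone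
Conditions: 3 M aq. HCl, MeOH–THF, 50 °C
Reagents that add atoms: none
Why: Acid-catalysed acetal exchange with methanol (MOM cleavage) should free C8a–OH while the benzyl ethers, methyl ethers and the hindered ketone are stable to dilute acid.

**Step 9**
Reactants: 17 2-(benzyloxy)-1-[6-(benzyloxy)-2-hydroxy-3,4-dimethoxyphenyl]ethanone; 18 3,4,5-trimethoxybenzoyl chloride
Product: 19 3-(benzyloxy)-2-[(benzyloxy)acetyl]-5,6-dimethoxyphenyl 3,4,5-trimethoxybenzoate
Conditions: Et3N, DMAP (cat.), CH2Cl2, 0 °C → rt
Reagents that add atoms: none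
Why: DMAP-catalysed O-acylation with the acid chloride should esterify C8a–OH, the only free hydroxyl.

**Step 10**
Reactants: 19 3-(benzyloxy)-2-[(benzyloxy)acetyl]-5,6-dimethoxyphenyl 3,4,5-trimethoxybenzoate
Product: 20 2-(benzyloxy)-1-[6-(benzyloxy)-2-hydroxy-3,4-dimethoxyphenyl]-3-(3,4,5-trimethoxyphenyl)propane-1,3-dione (racemic)
Conditions: LiN(SiMe3)2, THF, −20 °C → rt; AcOH quench
Reagents that add atoms: none
Why: Baker–Venkataraman rearrangement, in which the ketone enolate attacks the neighbouring aryl ester intramolecularly and the aroyl group moves from oxygen to carbon (C2–C3 bond); the new sp3 centre is formed racemic and is erased in step 11.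

**Step 11**
Reactants: 20 2-(benzyloxy)-1-[6-(benzyloxy)-2-hydroxy-3,4-dimethoxyphenyl]-3-(3,4,5-trimethoxyphenyl)propane-1,3-dione
Product: 21 3,5-bis(benzyloxy)-7,8-dimethoxy-2-(3,4,5-trimethoxyphenyl)-4H-chromen-4-one
Conditions: p-TsOH·H2O (cat.), toluene, 80 °C
Reagents that add atoms: none
Why: Acid-catalysed cyclodehydration, in which C8a–OH adds to the aroyl carbonyl (6-exo-trig hemiketal) and water is lost, should close the 4-pyranone ring C; any loss of the C5 benzyl group here is harmless because step 12 removes it anyway.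

**Step 12**
Reactants: 21 3,5-bis(benzyloxy)-7,8-dimethoxy-2-(3,4,5-trimethoxyphenyl)-4H-chromen-4-one
Product: 22 3,5-dihydroxy-7,8,3',4',5'-pentamethoxyflavone
Conditions: H2 (1 atm), 10% Pd/C, EtOAc–MeOH, rt
Reagents that add atoms: none
Why: Catalytic hydrogenolysis should cleave both benzyl ethers while the chromone double bond and the methyl ethers stay intact under these mild conditions.

**Compound list**

1 | 2,3-dimethoxyphenol | COc1cccc(O)c1OC | starting material
2 | 1,2-dimethoxy-3-(methoxymethoxy)benzene | COCOc1cccc(OC)c1OC | intermediate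
3 | [3,4-dimethoxy-2-(methoxymethoxy)phenyl]lithium | [Li]c1ccc(OC)c(OC)c1OCOC | intermediate (not isolated)
4 | dimethyl [3,4-dimethoxy-2-(methoxymethoxy)phenyl]boronate | COB(OC)c1ccc(OC)c(OC)c1OCOC | intermediate (not isolated)
5 | 3,4-dimethoxy-2-(methoxymethoxy)phenol | COCOc1c(O)ccc(OC)c1OC | intermediate
6 | 3,4-dimethoxy-2-(methoxymethoxy)phenyl N-(propan-2-yl)carbamate | CC(C)NC(=O)Oc1ccc(OC)c(OC)c1OCOC | intermediate
7 | 3,4-dimethoxy-2-(methoxymethoxy)phenyl N-[tert-butyl(dimethyl)silyl]-N-(propan-2-yl)carbamate | CC(C)N(C(=O)Oc1ccc(OC)c(OC)c1OCOC)[Si](C)(C)C(C)(C)C | intermediate (not isolated)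
8 | 6-lithio-3,4-dimethoxy-2-(methoxymethoxy)phenyl N-[tert-butyl(dimethyl)silyl]-N-(propan-2-yl)carbamate | [Li]c1cc(OC)c(OC)c(OCOC)c1OC(=O)N(C(C)C)[Si](C)(C)C(C)(C)C | intermediate (not isolated)
9 | 3,4-dimethoxy-2-(methoxymethoxy)-6-(trimethylsilyl)phenyl N-[tert-butyl(dimethyl)silyl]-N-(propan-2-yl)carbamate | C[Si](C)(C)c1cc(OC)c(OC)c(OCOC)c1OC(=O)N(C(C)C)[Si](C)(C)C(C)(C)C | intermediate (not isolated)
10 | 3,4-dimethoxy-2-(methoxymethoxy)-6-(trimethylsilyl)phenyl N-(propan-2-yl)carbamate | CC(C)NC(=O)Oc1c([Si](C)(C)C)cc(OC)c(OC)c1OCOC | intermediate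
11 | 3,4-dimethoxy-2-(methoxymethoxy)-6-(trimethylsilyl)phenol | COCOc1c(O)c([Si](C)(C)C)cc(OC)c1OC | intermediate (not isolated)
12 | 3,4-dimethoxy-2-(methoxymethoxy)-6-(trimethylsilyl)phenyl trifluoromethanesulfonate | COCOc1c(OS(=O)(=O)C(F)(F)F)c([Si](C)(C)C)cc(OC)c1OC | intermediate
13 | benzyloxyacetic acid | OC(=O)COCc1ccccc1 | starting material
14 | 4,5-dimethoxy-3-(methoxymethoxy)benzyne (1,2-didehydro-4,5-dimethoxy-3-(methoxymethoxy)benzene) | COCOC1=C(OC)C(OC)=CC#C1 | intermediate (not isolated)
15 | 2-(benzyloxy)-1-[6-hydroxy-3,4-dimethoxy-2-(methoxymethoxy)phenyl]ethanone | COCOc1c(OC)c(OC)cc(O)c1C(=O)COCc1ccccc1 | intermediate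
16 | 2-(benzyloxy)-1-[6-(benzyloxy)-3,4-dimethoxy-2-(methoxymethoxy)phenyl]ethanone | COCOc1c(OC)c(OC)cc(OCc2ccccc2)c1C(=O)COCc1ccccc1 | intermediate
17 | 2-(benzyloxy)-1-[6-(benzyloxy)-2-hydroxy-3,4-dimethoxyphenyl]ethanone | COc1cc(OCc2ccccc2)c(C(=O)COCc2ccccc2)c(O)c1OC | intermediate
18 | 3,4,5-trimethoxybenzoyl chloride | COc1cc(C(Cl)=O)cc(OC)c1OC | starting material
19 | 3-(benzyloxy)-2-[(benzyloxy)acetyl]-5,6-dimethoxyphenyl 3,4,5-trimethoxybenzoate | COc1cc(OCc2ccccc2)c(C(=O)COCc2ccccc2)c(OC(=O)c2cc(OC)c(OC)c(OC)c2)c1OC | intermediate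
20 | 2-(benzyloxy)-1-[6-(benzyloxy)-2-hydroxy-3,4-dimethoxyphenyl]-3-(3,4,5-trimethoxyphenyl)propane-1,3-dione (racemic) | COc1cc(OCc2ccccc2)c(C(=O)C(OCc2ccccc2)C(=O)c2cc(OC)c(OC)c(OC)c2)c(O)c1OC | intermediate
21 | 3,5-bis(benzyloxy)-7,8-dimethoxy-2-(3,4,5-trimethoxyphenyl)-4H-chromen-4-one | COc1cc(-c2oc3c(OC)c(OC)cc(OCc4ccccc4)c3c(=O)c2OCc2ccccc2)cc(OC)c1OC | intermediate
22 | 3,5-dihydroxy-7,8,3',4',5'-pentamethoxyflavone | COc1cc(-c2oc3c(OC)c(OC)cc(O)c3c(=O)c2O)cc(OC)c1OC | target

**Step count and risks**

Total step count: 12. Longest linear sequence: 12 steps (1 to 22); 13 and 18 are bought and enter at steps 6 and 9.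

Steps most likely to fail:

1. Step 6 (key step). The C4a aryl anion may be protonated before it reaches the ester carbonyl, so that only O-arylation of the acid occurs, or the product phenoxide may be arylated by further aryne. The fallback avoids the aryne; it sets out from 2 and comes back at 16.
   - Iridium-catalysed C–H borylation of 2 (B2pin2, [Ir(OMe)(cod)]2, 4,4'-di-tert-butyl-2,2'-bipyridine, THF, 80 °C) should go to C5, the only ring CH without an ortho substituent, giving 2-[3,4-dimethoxy-5-(methoxymethoxy)phenyl]-4,4,5,5-tetramethyl-1,3,2-dioxaborolane F1.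
   - Oxidation (H2O2, NaOH) would give 3,4-dimethoxy-5-(methoxymethoxy)phenol F2, and benzylation (BnBr, K2CO3, DMF) 5-(benzyloxy)-1,2-dimethoxy-3-(methoxymethoxy)benzene F3.
   - Lithiation with n-BuLi in THF at 0 °C, directed by the OMOM group to its one free ortho position C4a, would give [2-(benzyloxy)-4,5-dimethoxy-6-(methoxymethoxy)phenyl]lithium F4.
   - F4 is acylated by 2-(benzyloxy)-N-methoxy-N-methylacetamide F5 (made from 13 with 1,1'-carbonyldiimidazole and MeNHOMe·HCl) to give 16, and the route continues with step 8.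

2. Step 4. The silyl triflate used for N-silylation may attack the MOM ether, or the lithiated carbamate may undergo anionic ortho-Fries migration before it is silylated. The fallback replaces the carbamate route by halogenation and an O-to-C silyl shift; it sets out from 5 and comes back at 12.
   - Bromination of 5 (NBS, cat. i-Pr2NH, CH2Cl2, 0 °C) should go to C5, the only free position ortho or para to the hydroxyl, giving 6-bromo-3,4-dimethoxy-2-(methoxymethoxy)phenol F6.
   - O-Silylation with (Me3Si)2NH in THF at reflux would give [6-bromo-3,4-dimethoxy-2-(methoxymethoxy)phenoxy](trimethyl)silane F7.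
   - n-BuLi in THF at −78 °C would exchange bromine for lithium to give [4,5-dimethoxy-3-(methoxymethoxy)-2-(trimethylsilyloxy)phenyl]lithium F8, whose silyl group moves from oxygen to C5 (retro-Brook shift) to give lithium 3,4-dimethoxy-2-(methoxymethoxy)-6-(trimethylsilyl)phenolate F9.
   - Addition of Tf2O at −78 °C would convert F9 into 12.

3. Step 10. The ester may be cleaved back to 17, or the O-to-C aroyl transfer may stall at the hindered, α-oxygenated enolate. The fallback replaces steps 9 to 11 by an Allan–Robinson condensation; it sets out from 17 and comes back at 21.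
   - 17 would be heated with 3,4,5-trimethoxybenzoic anhydride F10 (made from 18 and commercial 3,4,5-trimethoxybenzoic acid with pyridine) and Et3N at about 160 °C.
   - Brief treatment with KOH in aqueous EtOH would cleave any surplus aroyl ester, giving 21 directly.

**Further compounds**

F1 | step 6 | 2-[3,4-dimethoxy-5-(methoxymethoxy)phenyl]-4,4,5,5-tetramethyl-1,3,2-dioxaborolane | COCOc1cc(B2OC(C)(C)C(C)(C)O2)cc(OC)c1OC
F2 | step 6 | 3,4-dimethoxy-5-(methoxymethoxy)phenol | COCOc1cc(O)cc(OC)c1OC
F3 | step 6 | 5-(benzyloxy)-1,2-dimethoxy-3-(methoxymethoxy)benzene | COCOc1cc(OCc2ccccc2)cc(OC)c1OC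
F4 | step 6 | [2-(benzyloxy)-4,5-dimethoxy-6-(methoxymethoxy)phenyl]lithium | COCOc1c([Li])c(OCc2ccccc2)cc(OC)c1OC
F5 | step 6 | 2-(benzyloxy)-N-methoxy-N-methylacetamide | CON(C)C(=O)COCc1ccccc1
F6 | step 4 | 6-bromo-3,4-dimethoxy-2-(methoxymethoxy)phenol | COCOc1c(O)c(Br)cc(OC)c1OC
F7 | step 4 | [6-bromo-3,4-dimethoxy-2-(methoxymethoxy)phenoxy](trimethyl)silane | COCOc1c(O[Si](C)(C)C)c(Br)cc(OC)c1OC
F8 | step 4 | [4,5-dimethoxy-3-(methoxymethoxy)-2-(trimethylsilyloxy)phenyl]lithium | COCOc1c(O[Si](C)(C)C)c([Li])cc(OC)c1OC
F9 | step 4 | lithium 3,4-dimethoxy-2-(methoxymethoxy)-6-(trimethylsilyl)phenolate | [Li+].COCOc1c([O-])c([Si](C)(C)C)cc(OC)c1OC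
F10 | step 10 | 3,4,5-trimethoxybenzoic anhydride | COc1cc(C(=O)OC(=O)c2cc(OC)c(OC)c(OC)c2)cc(OC)c1OC
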